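All runs stem from a simulated flask for substances that don't exist, and the scatter is random.

Take the Jd charge as your unit, as when you titrate active sites. The poison number, 0.386, is the charged [Jf] over the charged [Jd]: while it stays below one, it is the share of Jd that Jf, an irreversible inhibitor, takes one for one into Jk.

the same everywhere: Ja 0.57 M; Jb 0.57 M; Jc 1.14 M; Jd 5.7 mM; Je 74 mM; Jf 2.2 mM

| charge | Jg | remark | time |
|---|---|---|---|
| south-east | 2.2 mM | run made earlier |  |
| west | 4.9 mM | run made earlier |  |
| flask | 3.3 mM |  | 25 h |

- south-east (time / h: Jh / %, Jj / %): 2.50: 37.9, 24.5; 8.00: 52.8, 32.9; 15.0: 58.9, 35.4; 20.0: 57.3, 37.0; 30.0: 57.2, 37.3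
- west (time / h: Jh / %, Jj / %): 2.50: 33.5, 21.9; 5.00: 43.3, 26.5; 8.00: 48.4, 29.4; 15.0: 54.5, 33.3; 30.0: 56.3, 34.1

(standard deviation of a reading: 1 percentage point)

- Jd is single-handed; Ja and Jb are mirror images of each other, charged as a racemate, each of them at the stated concentration
- steps under discussion: Jc + Jd + Ja -> Jd + Jh; Jc + Jd + Jb -> Jd + Jj; Ja + Je <-> Jb + Je; Jd + Jf -> Jk; Jd + Jg <-> Jm
- an excess is the difference of the two amounts in percent of their sum
- an excess is below zero if the other one leads

* Jh and Jj together, in percent of the Ja and Jb charged together, at 25 h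
* excess of Jh over Jj in the product at 25 h
* whether the exchange between Ja and Jb keeps pace with the reaction: how far the product's excess at 25 h gets from its value without exchange to its value with instant exchange (above 80 % keeps pace, below 20 % hardly takes part, else lags behind)

I assume Jf acts early, which leaves you 61.4 % of the Jd charge in play. One number is not enough, though. South-east and west both have 0.386, yet at 2.50 h they read 62.4 % and 55.4 % product, and they differ in [Jg].

The flask's [Jg] lies 40.7 % of the way from south-east to west. Interpolating the 30.0 h readings gives 92.8 % product. South-east's total reads 94.3 % at 20.0 h and 94.5 % at 30.0 h, so I commit to the interpolated value for 25 h. The same interpolation gives an excess of 22.5 %.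

South-east's Jh reads 57.2 % at 30.0 h, more than the half of the total that was Ja, and its excess reads 21.5 % at 2.50 h and 21.1 % at 30.0 h. So I expect the exchange to keep pace in the flask.

The forecast, reasoning that “Jf removes 2.2 mM of Jd irreversibly”, gave 92.5 %, an excess of 23 % and "keeps pace". The flask gives 93.3 % and 23.3 %, and the exchange keeps pace, getting 98 % of the way.

    Jc + Jd + Ja → Jd + Jh (k = 4.80 M⁻² min⁻¹)
    Jc + Jd + Jb → Jd + Jj (k = 2.96 M⁻² min⁻¹)
    Ja + Je ⇌ Jb + Je, rate k3*[Je]*[Ja] forward; the back reaction follows from the equilibrium constant (k = 2.09 M⁻¹ min⁻¹)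
    Jd + Jf → Jk (k = 73.1 M⁻¹ min⁻¹)
    Jd + Jg ⇌ Jm, settled at all times (K = 347 M⁻¹)

In the flask, Jk stands at 38.6 % of the catalyst by 2.50 h and still at 38.6 % at 25.0 h, matching 0.386, while Jd at 37.0 % and Jm at 24.4 % make up the remaining 61.4 %. Reckoned at that free Jd, the half-life of Jf is 4.50 min, shorter than the 1.51 h by which half of the turnover to Jh up to 25 h is done.

Now take the neighbour with 0.0014 M of Jd. Its poison number is 1.57, above one, so Jf should take up the whole Jd charge and keep 36.4 % of its own charge. Computed, Jk holds 100 % of the catalyst, Jf stands at 36.4 %, and that neighbour's product reaches 5.77 % at 25 h.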